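**Retrosynthetic overview**
- The target is taken back to the C2-symmetric 2,5-diethoxy-3,6-bis(5-prenylindol-3-yl)-1,4-benzoquinone: one of its two equivalent vinylogous ethyl esters is saponified (OH), the other is exchanged with hydroperoxide in the last step (OOH).
- The quinone ring, the only ring that is built, is cut into a four-carbon maleoyl unit O=C–C(indolyl)=C(OEt)–C=O and a two-carbon ynol ether indolyl–C≡C–OEt. The maleoyl unit is a cobaltacyclopentenedione made by C–C insertion of monovalent cobalt into a squarate-derived cyclobutenedione. Both ring bonds between the two units form in one cobalt-mediated alkyne annulation.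
- Enabling feature: in the quinone ring each carbonyl carbon is flanked by one indolyl-bearing and one oxygen-bearing ring carbon (2,5-diindolyl-3,6-dioxy, head to tail). Each half is therefore a vinylogous ester O=C–C(indolyl)=C–O whose polarisation matches that of an ynol ether, and the two carbonyl carbons flanking one C=C are exactly what a cyclobutene-1,2-dione delivers.
- Both halves come from one 3-bromo-5-prenyl-1-(triisopropylsilyl)indole made from 5-bromoindole. Ring order: indole and cyclobutene rings are bought, the cobaltacycle is temporary, the quinone ring is closed in the key step.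

Key step: step 7

Assumption: the target, a vinylogous peroxy acid, is taken to be stable enough to isolate when kept cold, in the dark and free of base and transition metals. (prenyl = 3-methylbut-2-en-1-yl; TIPS = triisopropylsilyl)

**Step 1**
Reactants: 1 5-bromo-1H-indole
Product: 2 5-bromo-1-(triisopropylsilyl)-1H-indole
Conditions: NaH, THF, 0 °C; TIPSCl, 0 → 25 °C
Reagents that add atoms: chlorotriisopropylsilane (TIPSCl), CC(C)[Si](Cl)(C(C)C)C(C)C
Why: N-silylation of the sodium indolide (substitution at silicon) installs a bulky group that blocks N1 and shields C2, so the later metalations at C5 and C3 stay in place.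

**Step 2**
Reactants: 2 5-bromo-1-(triisopropylsilyl)-1H-indole; 3 1-bromo-3-methylbut-2-ene (prenyl bromide)
Product: 5 5-(3-methylbut-2-en-1-yl)-1-(triisopropylsilyl)-1H-indole, via 5-lithio-1-(triisopropylsilyl)indole 4 (not isolated)
Conditions: t-BuLi (2.1 equiv), THF, −78 °C; CuBr·SMe2 (10 mol %), 3, −78 → 0 °C
Reagents that add atoms: none
Why: bromine–lithium exchange followed by copper-catalysed allylic substitution at the unhindered primary carbon of prenyl bromide (SN2 mode) should give the linear prenyl group and not the reverse-prenyl isomer.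

**Step 3**
Reactants: 5 5-(3-methylbut-2-en-1-yl)-1-(triisopropylsilyl)-1H-indole
Product: 6 3-bromo-5-(3-methylbut-2-en-1-yl)-1-(triisopropylsilyl)-1H-indole
Conditions: NBS (1.0 equiv), THF, −78 °C, dark
Reagents that add atoms: N-bromosuccinimide, O=C1CCC(=O)N1Br
Why: electrophilic aromatic substitution at the enamine-like C3 of the N-silylindole should be faster at −78 °C than attack on the trisubstituted alkene, and the TIPS group shields C2.

**Step 4**
Reactants: 6 3-bromo-5-(3-methylbut-2-en-1-yl)-1-(triisopropylsilyl)-1H-indole; 7 3,4-diethoxycyclobut-3-ene-1,2-dione (diethyl squarate)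
Product: 10 3-ethoxy-4-[5-(3-methylbut-2-en-1-yl)-1-(triisopropylsilyl)-1H-indol-3-yl]cyclobut-3-ene-1,2-dione, via 3-lithioindole 8 (not isolated), via lithium cyclobutenolate adduct 9 (not isolated)
Conditions: t-BuLi (2.0 equiv), THF, −78 °C; cannulate into 7 (1.1 equiv), THF, −78 °C; (CF3CO)2O (1.2 equiv), −78 °C; aq. NaHCO3, 0 °C
Reagents that add atoms: water, O
Why: bromine–lithium exchange, 1,2-addition of the 3-lithioindole to one squarate carbonyl, trifluoroacetylation and ionisation of the tertiary alkoxide, then hydrolysis of the alkoxy-stabilised cyclobutenyl cation with loss of ethanol is the standard addition–rearrangement sequence from squarates to 3-alkoxy-4-arylcyclobutenediones.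

**Step 5**
Reactants: 10 3-ethoxy-4-[5-(3-methylbut-2-en-1-yl)-1-(triisopropylsilyl)-1H-indol-3-yl]cyclobut-3-ene-1,2-dione
Product: 11 chlorobis(triphenylphosphine)cobalt maleoyl complex (3-ethoxy-4-indolyl-1-cobaltacyclopent-3-ene-2,5-dione, trivalent cobalt)
Conditions: ClCo(PPh3)3 (1.05 equiv), benzene, 25 °C, argon; precipitate with hexane, filter, wash with Et2O
Reagents that add atoms: chlorotris(triphenylphosphine)cobalt, ClCo(PPh3)3, Cl[Co-3]([P+](c1ccccc1)(c1ccccc1)c1ccccc1)([P+](c1ccccc1)(c1ccccc1)c1ccccc1)[P+](c1ccccc1)(c1ccccc1)c1ccccc1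
Why: oxidative addition of monovalent cobalt into the strained C(=O)–C(=O) bond of a cyclobutenedione (C–C insertion) is the established entry to maleoylcobalt complexes, and filtration removes the liberated phosphine before the quinone is made.

**Step 6**
Reactants: 6 3-bromo-5-(3-methylbut-2-en-1-yl)-1-(triisopropylsilyl)-1H-indole; 12 ethoxyethyne (ethoxyacetylene)
Product: 15 3-(ethoxyethynyl)-5-(3-methylbut-2-en-1-yl)-1-(triisopropylsilyl)-1H-indole, via (ethoxyethynyl)lithium 13 (not isolated), via (ethoxyethynyl)zinc chloride 14 (not isolated)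
Conditions: 12, n-BuLi, THF, −78 °C; ZnCl2, −78 → 0 °C; 6, Pd(P(t-Bu)3)2 (5 mol %), THF, 25 → 40 °C; chromatography on Et3N-deactivated silica
Reagents that add atoms: none
Why: Negishi coupling of an alkynylzinc halide with the aryl bromide, where the bulky electron-rich phosphine should allow oxidative addition to the electron-rich 3-bromoindole at or below 40 °C, well under the temperature at which an ethyl ynol ether loses ethylene by retro-ene fragmentation.

**Step 7**
Reactants: 11 chlorobis(triphenylphosphine)cobalt maleoyl complex; 15 3-(ethoxyethynyl)-5-(3-methylbut-2-en-1-yl)-1-(triisopropylsilyl)-1H-indole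
Product: 17 2,5-diethoxy-3,6-bis[5-(3-methylbut-2-en-1-yl)-1-(triisopropylsilyl)-1H-indol-3-yl]cyclohexa-2,5-diene-1,4-dione, via cationic bis(acetonitrile) maleoylcobalt tetrafluoroborate 16 (not isolated)
Conditions: 11, AgBF4 (1.05 equiv), MeCN, 0 → 25 °C, filter off AgCl; 15 (1.2 equiv), MeCN/CH2Cl2, 25 → 45 °C; air work-up
Reagents that add atoms: none
Why: Chloride abstraction gives the 18-electron cation 16 (trivalent cobalt); ynol ether 15 displaces acetonitrile, the electron-rich acyl carbon next to the indolyl-bearing carbon migrates to the ethoxy-bearing alkyne carbon (electrophilic in the slipped, ketenium-like complex), and C–C reductive elimination from the seven-membered cobaltacycle joins the indolyl-bearing alkyne carbon to the acyl carbon next to the ethoxy-bearing carbon, releasing the quinone and monovalent cobalt. The closest known reaction type is the cobalt-mediated benzoquinone synthesis from cyclobutenediones and alkynes through maleoylcobalt complexes, a formal [4+2] annulation. The quinone ring is closed by migratory insertion followed by reductive elimination at cobalt, not by a pericyclic closure, and no stereocentre is formed. The step needs head-to-tail regioselectivity (3,6-diindolyl-2,5-diethoxy, not the 2,6-diindolyl isomer); the nucleophilic ynol-ether carbon (the one bearing the indole) should pair with the more electrophilic, cross-conjugated acyl carbon and the electrophilic ynol-ether carbon with the vinylogous-ester acyl carbon, so either order of bond formation leads to the same isomer, and the bulky N-silylindolyl group twisted out of conjugation leaves ethoxy as the dominant donor in the maleoyl unit. Silver is removed as AgCl before the ynol ether is added so that it cannot activate the alkyne, and the N-silyl groups keep the indoles from binding cobalt.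

**Step 8**
Reactants: 17 2,5-diethoxy-3,6-bis[5-(3-methylbut-2-en-1-yl)-1-(triisopropylsilyl)-1H-indol-3-yl]cyclohexa-2,5-diene-1,4-dione
Product: 18 2,5-diethoxy-3,6-bis[5-(3-methylbut-2-en-1-yl)-1H-indol-3-yl]cyclohexa-2,5-diene-1,4-dione (cochliodinol diethyl ether)
Conditions: Bu4NF (2.4 equiv), AcOH (2.4 equiv), THF, 0 °C
Reagents that add atoms: none
Why: fluoride-induced N-desilylation of both indoles, buffered with acetic acid so that the two vinylogous ethyl esters of the quinone are not hydrolysed or exchanged.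

**Step 9**
Reactants: 18 2,5-diethoxy-3,6-bis[5-(3-methylbut-2-en-1-yl)-1H-indol-3-yl]cyclohexa-2,5-diene-1,4-dione
Product: 19 2-ethoxy-5-hydroxy-3,6-bis[5-(3-methylbut-2-en-1-yl)-1H-indol-3-yl]cyclohexa-2,5-diene-1,4-dione (cochliodinol monoethyl ether)
Conditions: LiOH·H2O (3 equiv), THF/H2O (3:1), 0 → 25 °C; 1 M HCl to pH 2, 0 °C
Reagents that add atoms: lithium hydroxide, [Li+].[OH-]
Why: addition–elimination of hydroxide at a vinylogous ester (saponification of an alkoxyquinone) should stop after one exchange because the product is a delocalised hydroxyquinone anion, and the two ethoxy groups are equivalent by C2 symmetry so only one mono-ether can form.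

**Step 10**
Reactants: 19 2-ethoxy-5-hydroxy-3,6-bis[5-(3-methylbut-2-en-1-yl)-1H-indol-3-yl]cyclohexa-2,5-diene-1,4-dione
Product: 20 hydroperoxycochliodinol, 2-hydroperoxy-5-hydroxy-3,6-bis[5-(3-methylbut-2-en-1-yl)-1H-indol-3-yl]cyclohexa-2,5-diene-1,4-dione
Conditions: 30% aq. H2O2 (10 equiv), LiOH·H2O (2.2 equiv), THF/H2O (3:1), 0 °C, dark; cold 0.5 M HCl to pH 3, extract, no reductive quench
Reagents that add atoms: hydrogen peroxide, OO
Why: Proposed new method: hydroperoxide anion, an alpha-effect nucleophile, should add to the ethoxy-bearing ring carbon (beta to the ring carbonyl) of the quinone monoanion and the tetrahedral intermediate should expel ethoxide, an addition–elimination at a vinylogous ester that is the vinylogue of the LiOOH perhydrolysis of esters to peroxy acids, with the hydroxide or amine exchange of alkoxyquinones and the displacement of halide from halogenated quinones by hydroperoxide as the closest known reaction types; the hydroxyquinone half is masked as its anion and the product as its peroxy anion, which should not be substituted again.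

**Compound list**
1 | 5-bromo-1H-indole | Brc1ccc2[nH]ccc2c1 | starting material
2 | 5-bromo-1-(triisopropylsilyl)-1H-indole | CC(C)[Si](C(C)C)(C(C)C)n1ccc2cc(Br)ccc21 | intermediate
3 | 1-bromo-3-methylbut-2-ene | CC(C)=CCBr | starting material
4 | 5-lithio-1-(triisopropylsilyl)-1H-indole | [Li]c1ccc2c(ccn2[Si](C(C)C)(C(C)C)C(C)C)c1 | intermediate
5 | 5-(3-methylbut-2-en-1-yl)-1-(triisopropylsilyl)-1H-indole | CC(C)=CCc1ccc2c(ccn2[Si](C(C)C)(C(C)C)C(C)C)c1 | intermediate
6 | 3-bromo-5-(3-methylbut-2-en-1-yl)-1-(triisopropylsilyl)-1H-indole | CC(C)=CCc1ccc2c(c1)c(Br)cn2[Si](C(C)C)(C(C)C)C(C)C | intermediate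
7 | 3,4-diethoxycyclobut-3-ene-1,2-dione | CCOC1=C(OCC)C(=O)C1=O | starting material
8 | 3-lithio-5-(3-methylbut-2-en-1-yl)-1-(triisopropylsilyl)-1H-indole | CC(C)=CCc1ccc2c(c1)c([Li])cn2[Si](C(C)C)(C(C)C)C(C)C | intermediate
9 | lithium 2,3-diethoxy-4-oxo-1-[5-(3-methylbut-2-en-1-yl)-1-(triisopropylsilyl)-1H-indol-3-yl]cyclobut-2-en-1-olate (racemic) | CCOC1=C(OCC)C(O[Li])(c2cn([Si](C(C)C)(C(C)C)C(C)C)c3ccc(CC=C(C)C)cc23)C1=O | intermediate
10 | 3-ethoxy-4-[5-(3-methylbut-2-en-1-yl)-1-(triisopropylsilyl)-1H-indol-3-yl]cyclobut-3-ene-1,2-dione | CCOC1=C(c2cn([Si](C(C)C)(C(C)C)C(C)C)c3ccc(CC=C(C)C)cc23)C(=O)C1=O | intermediate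
11 | chlorobis(triphenylphosphine)cobalt maleoyl complex of 10 (1-cobaltacyclopent-3-ene-2,5-dione) | CCOC1=C(c2cn([Si](C(C)C)(C(C)C)C(C)C)c3ccc(CC=C(C)C)cc23)C(=O)[Co-2](Cl)([P+](c2ccccc2)(c2ccccc2)c2ccccc2)([P+](c2ccccc2)(c2ccccc2)c2ccccc2)C1=O | intermediate
12 | ethoxyethyne | CCOC#C | starting material
13 | (ethoxyethynyl)lithium | CCOC#C[Li] | intermediate
14 | (ethoxyethynyl)zinc chloride | CCOC#C[Zn]Cl | intermediate
15 | 3-(ethoxyethynyl)-5-(3-methylbut-2-en-1-yl)-1-(triisopropylsilyl)-1H-indole | CCOC#Cc1cn([Si](C(C)C)(C(C)C)C(C)C)c2ccc(CC=C(C)C)cc12 | intermediate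
16 | bis(acetonitrile)bis(triphenylphosphine)cobalt maleoyl cation, tetrafluoroborate | CCOC1=C(c2cn([Si](C(C)C)(C(C)C)C(C)C)c3ccc(CC=C(C)C)cc23)C(=O)[Co-3]([N+]#CC)([N+]#CC)([P+](c2ccccc2)(c2ccccc2)c2ccccc2)([P+](c2ccccc2)(c2ccccc2)c2ccccc2)C1=O.F[B-](F)(F)F | intermediate
17 | 2,5-diethoxy-3,6-bis[5-(3-methylbut-2-en-1-yl)-1-(triisopropylsilyl)-1H-indol-3-yl]cyclohexa-2,5-diene-1,4-dione | CCOC1=C(c2cn([Si](C(C)C)(C(C)C)C(C)C)c3ccc(CC=C(C)C)cc23)C(=O)C(OCC)=C(c2cn([Si](C(C)C)(C(C)C)C(C)C)c3ccc(CC=C(C)C)cc23)C1=O | intermediate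
18 | 2,5-diethoxy-3,6-bis[5-(3-methylbut-2-en-1-yl)-1H-indol-3-yl]cyclohexa-2,5-diene-1,4-dione | CCOC1=C(c2c[nH]c3ccc(CC=C(C)C)cc23)C(=O)C(OCC)=C(c2c[nH]c3ccc(CC=C(C)C)cc23)C1=O | intermediate
19 | 2-ethoxy-5-hydroxy-3,6-bis[5-(3-methylbut-2-en-1-yl)-1H-indol-3-yl]cyclohexa-2,5-diene-1,4-dione | CCOC1=C(c2c[nH]c3ccc(CC=C(C)C)cc23)C(=O)C(O)=C(c2c[nH]c3ccc(CC=C(C)C)cc23)C1=O | intermediate
20 | hydroperoxycochliodinol | CC(C)=CCc1ccc2[nH]cc(C3=C(O)C(=O)C(c4c[nH]c5ccc(CC=C(C)C)cc45)=C(OO)C3=O)c2c1 | target

**Step count and risks**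
Total step count: 10. Longest linear sequence: 9 steps (1, 2, 3, 4, 5, 7, 8, 9, 10).

Steps most likely to fail:

1. Step 10. Nucleophilic epoxidation of the quinone double bond, Hooker-type oxidative ring cleavage of the hydroxyquinone anion, or base-induced decay of the peroxy anion may outrun the exchange of ethoxide. The fallback sets out from 18 and comes back at 20. Exhaustive saponification of 18 (NaOH, aqueous EtOH, reflux, then acid) should give cochliodinol F1. Oxalyl chloride (1 equiv) with catalytic DMF in CH2Cl2 at −20 °C, the known conversion of hydroxyquinones into chloroquinones, should turn one of its two equivalent hydroxyls into the vinylogous acid chloride 2-chloro-5-hydroxy-3,6-bis[5-(3-methylbut-2-en-1-yl)-1H-indol-3-yl]cyclohexa-2,5-diene-1,4-dione F2. Treating F2 with H2O2 and NaHCO3 in aqueous MeCN at 0 °C, the known substitution of halide in halogenated quinones by hydroperoxide near neutral pH, should give 20.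

2. Step 7. Head-to-head alkyne insertion giving the 2,6-diindolyl isomer, cobalt-induced oligomerisation or hydration of the ynol ether, or poor turnover of the stoichiometric complex may defeat the annulation. The fallback sets out from 6 and comes back at 17, with the regiochemistry fixed by a dihaloquinone instead of an insertion. Lithiation of 6 to 8 and quenching with 2-isopropoxy-4,4,5,5-tetramethyl-1,3,2-dioxaborolane should give the boronate 5-(3-methylbut-2-en-1-yl)-3-(4,4,5,5-tetramethyl-1,3,2-dioxaborolan-2-yl)-1-(triisopropylsilyl)-1H-indole F3. Tetrabromo-1,4-benzoquinone with NaOEt (2 equiv) in EtOH should give 2,5-dibromo-3,6-diethoxycyclohexa-2,5-diene-1,4-dione F4. A double Suzuki–Miyaura coupling of F4 with F3 (PdCl2(dppf), K3PO4, dioxane, 80 °C), as used for 2,5-diaryl-3,6-dialkoxyquinones, should then give 17.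

3. Step 6. Slow oxidative addition to the electron-rich 3-bromoindole, retro-ene loss of ethylene from the ynol ether, or its hydration on silica may erode the coupling. The fallback sets out from 6 and comes back at 15, making the alkyne by elimination instead of coupling. Ethoxyacetyl chloride, N,O-dimethylhydroxylamine hydrochloride and Et3N should give 2-ethoxy-N-methoxy-N-methylacetamide F5. Acylation of 8 (from 6, t-BuLi) with F5 should give the ketone 2-ethoxy-1-[5-(3-methylbut-2-en-1-yl)-1-(triisopropylsilyl)-1H-indol-3-yl]ethan-1-one F6. LiN(SiMe3)2 and PhNTf2 (THF, −78 °C) should give the (Z)-enol triflate (Z)-2-ethoxy-1-[5-(3-methylbut-2-en-1-yl)-1-(triisopropylsilyl)-1H-indol-3-yl]ethenyl trifluoromethanesulfonate F7 through the chelated enolate. KOt-Bu (THF, −78 → 0 °C) should then give 15 by anti elimination, the known route from α-alkoxy ketones to ynol ethers.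

**Further compounds**
F1 | step 10 | 2,5-dihydroxy-3,6-bis[5-(3-methylbut-2-en-1-yl)-1H-indol-3-yl]cyclohexa-2,5-diene-1,4-dione (cochliodinol) | CC(C)=CCc1ccc2[nH]cc(C3=C(O)C(=O)C(c4c[nH]c5ccc(CC=C(C)C)cc45)=C(O)C3=O)c2c1
F2 | step 10 | 2-chloro-5-hydroxy-3,6-bis[5-(3-methylbut-2-en-1-yl)-1H-indol-3-yl]cyclohexa-2,5-diene-1,4-dione | CC(C)=CCc1ccc2[nH]cc(C3=C(O)C(=O)C(c4c[nH]c5ccc(CC=C(C)C)cc45)=C(Cl)C3=O)c2c1
F3 | step 7 | 5-(3-methylbut-2-en-1-yl)-3-(4,4,5,5-tetramethyl-1,3,2-dioxaborolan-2-yl)-1-(triisopropylsilyl)-1H-indole | CC(C)=CCc1ccc2c(c1)c(B1OC(C)(C)C(C)(C)O1)cn2[Si](C(C)C)(C(C)C)C(C)C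
F4 | step 7 | 2,5-dibromo-3,6-diethoxycyclohexa-2,5-diene-1,4-dione | CCOC1=C(Br)C(=O)C(OCC)=C(Br)C1=O
F5 | step 6 | 2-ethoxy-N-methoxy-N-methylacetamide | CCOCC(=O)N(C)OC
F6 | step 6 | 2-ethoxy-1-[5-(3-methylbut-2-en-1-yl)-1-(triisopropylsilyl)-1H-indol-3-yl]ethan-1-one | CCOCC(=O)c1cn([Si](C(C)C)(C(C)C)C(C)C)c2ccc(CC=C(C)C)cc12
F7 | step 6 | (Z)-2-ethoxy-1-[5-(3-methylbut-2-en-1-yl)-1-(triisopropylsilyl)-1H-indol-3-yl]ethenyl trifluoromethanesulfonate | CCO/C=C(\OS(=O)(=O)C(F)(F)F)c1cn([Si](C(C)C)(C(C)C)C(C)C)c2ccc(CC=C(C)C)cc12
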